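**Retrosynthetic overview**

1. Target ← hydrogenolysis of six benzyl groups (five ethers, one ester). The C3 diol ← osmylation of a C3 methylidene group on the face opposite C2–OBn and the C1 aryl group ← C3 ketone (a 2-tetralone). A carbon nucleophile on the ketone would be expected to use that same open face and give the 3-epimer, so carbon is installed first and oxygen second.
2. Ring B is the only ring made (ring A and the pendant ring are bought). It closes at C4–C4a by Pd-catalysed α-arylation of the methyl ketone with the ring-A bromide.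
3. The open-chain precursor ← three-component union at C1: C1–C1' and C1–C2 form in one pot from the ring-A aldehyde, 2,6-bis(benzyloxy)phenol and racemic benzyl 2-benzyloxyacetoacetate, through a para-quinone methide and a catalytic asymmetric 1,6-addition that sets C1 and C2.
4. Feature on which this rests: C1 is bonded at once to C8a of ring A, to C1' of the pendant pyrogallol ring and to the C2 carbinol carbon, and the pendant ring carries an oxygen (on C4') para to C1. That ring can therefore be drawn as a para-quinone methide whose exocyclic, electrophilic carbon is C1.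
5. A benzyl ester is used so that the acid is freed in the last step without saponifying a hindered β-hydroxy ester.

Key step: step 6

Assumption: the sense of induction of the cinchona squaramide cannot be predicted with certainty; the catalyst is defined as the pseudoenantiomer that gives the (S,S) adduct, and the first experiment shows which that is. Tetralin locants C1–C8a are used for the corresponding atoms of all intermediates.

**Route**

Step 1
Reactants: 1 6-bromoisovanillin (2-bromo-5-hydroxy-4-methoxybenzaldehyde)
Product: 2 5-(benzyloxy)-2-bromo-4-methoxybenzaldehyde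
Conditions: BnBr, K2CO3, DMF, 25 °C
Reagents that add atoms: benzyl bromide, BrCc1ccccc1
Why: Williamson ether synthesis in which the phenoxide displaces bromide from benzyl bromide while the aldehyde and the aryl bromide are inert.

Step 2
Reactants: 3 2,6-dihydroxybenzaldehyde
Product: 4 2,6-bis(benzyloxy)benzaldehyde
Conditions: BnBr (2.2 equiv), K2CO3, DMF, 60 °C
Reagents that add atoms: benzyl bromide, BrCc1ccccc1
Why: Double Williamson etherification, with gentle heating to overcome the hydrogen bonding of the two phenols to the aldehyde, which has no enolisable hydrogen.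

Step 3
Reactants: 4 2,6-bis(benzyloxy)benzaldehyde
Product: 6 2,6-bis(benzyloxy)phenol, via 2,6-bis(benzyloxy)phenyl formate 5 (not isolated)
Conditions: mCPBA, CH2Cl2, 0 °C to 25 °C; aq. NaHCO3 wash; then K2CO3 (cat.), MeOH, 25 °C
Reagents that add atoms: meta-chloroperoxybenzoic acid, OOC(=O)c1cccc(Cl)c1
Why: Baeyer–Villiger (Dakin-type) oxidation in which the electron-rich aryl group migrates in the Criegee intermediate to give aryl formate 5, whose methanolysis frees the phenol carrying the peracid oxygen.

Step 4
Reactants: 7 benzyl acetoacetate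
Product: 8 benzyl 2-diazo-3-oxobutanoate
Conditions: 4-acetamidobenzenesulfonyl azide, Et3N, MeCN, 0 °C to 25 °C
Reagents that add atoms: 4-acetamidobenzenesulfonyl azide, CC(=O)Nc1ccc(cc1)S(=O)(=O)N=[N+]=[N-]
Why: Regitz diazo transfer, the ammonium enolate of the β-keto ester attacking the terminal nitrogen of the sulfonyl azide with loss of the sulfonamide.

Step 5
Reactants: 8 benzyl 2-diazo-3-oxobutanoate
Product: 9 benzyl 2-(benzyloxy)-3-oxobutanoate (racemic)
Conditions: BnOH (1.5 equiv), Rh2(OAc)4 (1 mol%), CH2Cl2, 40 °C
Reagents that add atoms: benzyl alcohol, OCc1ccccc1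
Why: Rhodium carbenoid O–H insertion, the electrophilic carbenoid from Rh2(OAc)4 being trapped by benzyl alcohol through an oxonium ylide and proton shift to give a racemic keto ester whose single C2–H is labile.

Step 6
Reactants: 2 5-(benzyloxy)-2-bromo-4-methoxybenzaldehyde; 6 2,6-bis(benzyloxy)phenol; 9 benzyl 2-(benzyloxy)-3-oxobutanoate
Product: 12 benzyl (2S)-2-(benzyloxy)-2-[(S)-[5-(benzyloxy)-2-bromo-4-methoxyphenyl][3,5-bis(benzyloxy)-4-hydroxyphenyl]methyl]-3-oxobutanoate, via Mannich base 10 (not isolated), via quinone methide 11 (not isolated)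
Conditions: 2, 6, morpholine (1.1 equiv), 4 Å molecular sieves, toluene, 70 °C; then 9 (1.3 equiv), quinine- or quinidine-derived 3,5-bis(trifluoromethyl)phenyl squaramide (10 mol%, whichever pseudoenantiomer delivers (S,S)-12), toluene, 25–40 °C
Reagents that add atoms: none
Why: Morpholine converts aldehyde 2 into an iminium ion that is attacked by the carbon para to the hydroxyl of 6 to give Mannich base 10 (bond C1–C1'), the phenoxide–ammonium tautomer of 10 expels morpholine to give quinone methide 11, and the catalyst-bound enol of 9 adds through C2 to the exocyclic carbon of 11 (bond C1–C2), which restores the aromatic pendant ring. The closest known reactions are the phenol/aldehyde/secondary-amine condensation that leads to para-quinone methides and the bifunctional squaramide- or thiourea-catalysed asymmetric 1,6-addition of 1,3-dicarbonyl compounds to para-quinone methides, including ones generated in the flask. No ring closes in this step; it joins the three fragments through two skeletal bonds and leaves the aryl bromide and the methyl ketone as the handles for ring B. C1 is set by the face of 11 left open when the squaramide N–H pair binds the quinone carbonyl, and C2 by the face of the enolate held as an ion pair on the protonated quinuclidine of the same catalyst molecule, so both centres are under catalyst control and, because C2–H of 9 is labile, both enantiomers of 9 should converge on one product. The step needs para attack on the phenol (both ortho positions carry benzyloxy groups and the para carbon is the only free position conjugated with the phenol oxygen), 1,6-addition only (2 cannot enolise, 9 has one acidic hydrogen and cannot condense, and 11 is symmetrical about its exocyclic bond so only facial selection is asked of the catalyst) and a slow racemic background, which the weakly basic morpholine, largely stored as 10, should keep low.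

Step 7
Reactants: 12 the open-chain phenol from step 6
Product: 13 benzyl (2S)-2-(benzyloxy)-2-[(S)-[5-(benzyloxy)-2-bromo-4-methoxyphenyl][3,4,5-tris(benzyloxy)phenyl]methyl]-3-oxobutanoate
Conditions: BnBr, K2CO3, DMF, 0 °C to 25 °C
Reagents that add atoms: benzyl bromide, BrCc1ccccc1
Why: Williamson etherification of the acidic 2,6-dialkoxyphenol at low temperature, which also closes the only path (retro-1,6-addition through the phenoxide) by which C1 and C2 could be lost, C2 having no hydrogen and K2CO3 being too weak to enolise the methyl ketone.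

Step 8
Reactants: 13 the perbenzylated bromo methyl ketone
Product: 14 benzyl (1S,2S)-2,7-bis(benzyloxy)-6-methoxy-3-oxo-1-[3,4,5-tris(benzyloxy)phenyl]-1,2,3,4-tetrahydronaphthalene-2-carboxylate
Conditions: Pd(OAc)2 (5 mol%), XPhos (10 mol%), anhydrous K3PO4 (2.5 equiv), toluene, 80 °C, argon
Reagents that add atoms: none
Why: Buchwald–Hartwig-type intramolecular ketone α-arylation in which zerovalent palladium formed from Pd(OAc)2 and XPhos inserts into the C–Br bond, K3PO4 generates the only possible enolate (on the methyl group, C2 being quaternary) and reductive elimination from the arylpalladium enolate closes six-membered ring B at C4–C4a without touching C1 or C2, neither of which bears a hydrogen next to a carbonyl group.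

Step 9
Reactants: 14 the 2-tetralone
Product: 15 benzyl (1S,2S)-2,7-bis(benzyloxy)-6-methoxy-3-methylidene-1-[3,4,5-tris(benzyloxy)phenyl]-1,2,3,4-tetrahydronaphthalene-2-carboxylate
Conditions: Zn, CH2Br2, TiCl4, THF (reagent pre-formed at 5 °C); 14 in CH2Cl2, 0 °C to 25 °C; NaHCO3 work-up
Reagents that add atoms: dibromomethane, BrCBr
Why: Lombardo–Takai methylenation, whose non-basic zinc–titanium methylene reagent converts hindered, easily enolised ketones into methylidene compounds and leaves esters alone, the neutral work-up guarding against migration of the double bond into conjugation with ring A.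

Step 10
Reactants: 15 the exocyclic alkene
Product: 16 benzyl (1S,2S,3R)-2,7-bis(benzyloxy)-3-hydroxy-3-(hydroxymethyl)-6-methoxy-1-[3,4,5-tris(benzyloxy)phenyl]-1,2,3,4-tetrahydronaphthalene-2-carboxylate
Conditions: OsO4 (5 mol%), N-methylmorpholine N-oxide (1.5 equiv), acetone–H2O, 25 °C
Reagents that add atoms: osmium tetroxide, O=[Os](=O)(=O)=O; N-methylmorpholine N-oxide, C[N+]1([O-])CCOCC1; water, O
Why: Upjohn dihydroxylation, OsO4 adding suprafacially to the 1,1-disubstituted alkene on the face anti to the allylic C2–OBn bond (the usual sense for allylic ethers), which is also the face remote from the C1 aryl group, so that C3–OH should end up cis to the C2 ester and CH2OH cis to C2–OBn and the aryl group, that is 3R.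

Step 11
Reactants: 16 the protected diol ester
Product: 17 (1S,2S,3R)-2,3,7-trihydroxy-3-(hydroxymethyl)-6-methoxy-1-(3,4,5-trihydroxyphenyl)-1,2,3,4-tetrahydronaphthalene-2-carboxylic acid (CNP0174537.1)
Conditions: H2 (1 atm), Pd(OH)2 on carbon, THF–MeOH, 25 °C; filtration under argon
Reagents that add atoms: none
Why: Catalytic hydrogenolysis cleaves the five benzyl ethers and the benzyl ester in one neutral operation, while the methyl ether, the C1 diarylmethine and the three stereocentres are inert and the air-sensitive pyrogallol is never exposed to base.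

**Compound list**

1 | 6-bromoisovanillin (2-bromo-5-hydroxy-4-methoxybenzaldehyde) | COc1cc(Br)c(C=O)cc1O | starting material
2 | 5-(benzyloxy)-2-bromo-4-methoxybenzaldehyde | COc1cc(Br)c(C=O)cc1OCc1ccccc1 | intermediate
3 | 2,6-dihydroxybenzaldehyde | O=Cc1c(O)cccc1O | starting material
4 | 2,6-bis(benzyloxy)benzaldehyde | O=Cc1c(OCc2ccccc2)cccc1OCc1ccccc1 | intermediate
5 | 2,6-bis(benzyloxy)phenyl formate (not isolated) | O=COc1c(OCc2ccccc2)cccc1OCc1ccccc1 | intermediate
6 | 2,6-bis(benzyloxy)phenol | Oc1c(OCc2ccccc2)cccc1OCc1ccccc1 | intermediate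
7 | benzyl acetoacetate (benzyl 3-oxobutanoate) | CC(=O)CC(=O)OCc1ccccc1 | starting material
8 | benzyl 2-diazo-3-oxobutanoate | CC(=O)C(=[N+]=[N-])C(=O)OCc1ccccc1 | intermediate
9 | benzyl 2-(benzyloxy)-3-oxobutanoate (racemic) | CC(=O)C(OCc1ccccc1)C(=O)OCc1ccccc1 | intermediate
10 | Mannich base, 2,6-bis(benzyloxy)-4-[[5-(benzyloxy)-2-bromo-4-methoxyphenyl](morpholin-4-yl)methyl]phenol (racemic, not isolated) | COc1cc(Br)c(cc1OCc1ccccc1)C(N1CCOCC1)c1cc(OCc2ccccc2)c(O)c(OCc2ccccc2)c1 | intermediate
11 | quinone methide, 2,6-bis(benzyloxy)-4-[[5-(benzyloxy)-2-bromo-4-methoxyphenyl]methylidene]cyclohexa-2,5-dien-1-one (not isolated) | COc1cc(Br)c(cc1OCc1ccccc1)C=C1C=C(OCc2ccccc2)C(=O)C(OCc2ccccc2)=C1 | intermediate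
12 | benzyl (2S)-2-(benzyloxy)-2-[(S)-[5-(benzyloxy)-2-bromo-4-methoxyphenyl][3,5-bis(benzyloxy)-4-hydroxyphenyl]methyl]-3-oxobutanoate | COc1cc(Br)c(cc1OCc1ccccc1)[C@H](c1cc(OCc2ccccc2)c(O)c(OCc2ccccc2)c1)[C@@](OCc1ccccc1)(C(=O)OCc1ccccc1)C(C)=O | intermediate
13 | benzyl (2S)-2-(benzyloxy)-2-[(S)-[5-(benzyloxy)-2-bromo-4-methoxyphenyl][3,4,5-tris(benzyloxy)phenyl]methyl]-3-oxobutanoate | COc1cc(Br)c(cc1OCc1ccccc1)[C@H](c1cc(OCc2ccccc2)c(OCc2ccccc2)c(OCc2ccccc2)c1)[C@@](OCc1ccccc1)(C(=O)OCc1ccccc1)C(C)=O | intermediate
14 | benzyl (1S,2S)-2,7-bis(benzyloxy)-6-methoxy-3-oxo-1-[3,4,5-tris(benzyloxy)phenyl]-1,2,3,4-tetrahydronaphthalene-2-carboxylate | COc1cc2c(cc1OCc1ccccc1)[C@H](c1cc(OCc3ccccc3)c(OCc3ccccc3)c(OCc3ccccc3)c1)[C@@](OCc1ccccc1)(C(=O)OCc1ccccc1)C(=O)C2 | intermediate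
15 | benzyl (1S,2S)-2,7-bis(benzyloxy)-6-methoxy-3-methylidene-1-[3,4,5-tris(benzyloxy)phenyl]-1,2,3,4-tetrahydronaphthalene-2-carboxylate | COc1cc2c(cc1OCc1ccccc1)[C@H](c1cc(OCc3ccccc3)c(OCc3ccccc3)c(OCc3ccccc3)c1)[C@@](OCc1ccccc1)(C(=O)OCc1ccccc1)C(=C)C2 | intermediate
16 | benzyl (1S,2S,3R)-2,7-bis(benzyloxy)-3-hydroxy-3-(hydroxymethyl)-6-methoxy-1-[3,4,5-tris(benzyloxy)phenyl]-1,2,3,4-tetrahydronaphthalene-2-carboxylate | COc1cc2c(cc1OCc1ccccc1)[C@H](c1cc(OCc3ccccc3)c(OCc3ccccc3)c(OCc3ccccc3)c1)[C@@](OCc1ccccc1)(C(=O)OCc1ccccc1)[C@](O)(CO)C2 | intermediate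
17 | (1S,2S,3R)-2,3,7-trihydroxy-3-(hydroxymethyl)-6-methoxy-1-(3,4,5-trihydroxyphenyl)-1,2,3,4-tetrahydronaphthalene-2-carboxylic acid | COc1cc2c(cc1O)[C@H](c1cc(O)c(O)c(O)c1)[C@@](O)(C(=O)O)[C@](O)(CO)C2 | target

**Step count and risks**

Total steps: 11. Longest linear sequence: 8 (steps 2, 3, 6–11 from 2,6-dihydroxybenzaldehyde; equally steps 4, 5, 6–11 from benzyl acetoacetate).

Steps most likely to fail:

Step 6. The quinone methide may be intercepted by a second molecule of phenol, the free amine may promote a racemic background addition, or the catalyst may give insufficient facial control at C1 or C2. The fallback sets out from 6 and 2 and comes back at 12, separating electrophile generation from the amine. Bromination of the sodium phenoxide of 6 (NaH, then NBS, −40 °C) should give 4-bromo-2,6-bis(benzyloxy)phenol F1. Deprotonation with MeLi and bromine–lithium exchange with t-BuLi (THF, −78 °C) gives an aryllithium phenoxide that adds to aldehyde 2 to give the para-hydroxybenzhydrol 2,6-bis(benzyloxy)-4-[[5-(benzyloxy)-2-bromo-4-methoxyphenyl](hydroxy)methyl]phenol F2. A chiral BINOL-derived phosphoric acid (the 3,3'-bis(2,4,6-triisopropylphenyl) catalyst, CH2Cl2, molecular sieves) then dehydrates F2 to quinone methide 11 and directs the addition of 9 within a hydrogen-bonded ion pair, giving 12 with no amine present. Acid-catalysed generation of quinone methides from hydroxybenzyl alcohols with asymmetric addition of carbon nucleophiles is known chemistry.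

Step 8. Oxidative addition into the hindered, electron-rich bromide may be slow, the arylpalladium intermediate may instead arylate an ortho C–H of the pendant ring, or the base may fragment the keto ester. The fallback sets out from 13 and comes back at 14 and avoids any external base. Silylation of the methyl ketone (TMSOTf, Et3N, CH2Cl2, 0 °C) gives the silyl enol ether benzyl (2S)-2-(benzyloxy)-2-[(S)-[5-(benzyloxy)-2-bromo-4-methoxyphenyl][3,4,5-tris(benzyloxy)phenyl]methyl]-3-[(trimethylsilyl)oxy]but-3-enoate F3. Its tin enolate, formed in the flask with Bu3SnF, is coupled intramolecularly under PdCl2[P(o-tolyl)3]2 catalysis (toluene, 100 °C), the known arylation of methyl ketone silyl enol ethers with aryl bromides, to give 14.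

Step 10. Facial selectivity at C3 may be poor or reversed if the axial ester at C2 shields the alkene more than the C2 benzyloxy and C1 aryl groups do. The fallback sets out from 14 and comes back at 17; it turns the same substrate bias around by adding carbon, not oxygen, to that face. Corey–Chaykovsky reaction of ketone 14 with dimethylsulfonium methylide (trimethylsulfonium iodide, KN(SiMe3)2, THF, −20 °C to 0 °C) should give the spiro-epoxide benzyl (1S,2S,3R)-2,7-bis(benzyloxy)-6-methoxy-1-[3,4,5-tris(benzyloxy)phenyl]-1,4-dihydro-2H-spiro[naphthalene-3,2'-oxirane]-2-carboxylate F4, with CH2 on the benzyloxy face and oxygen on the ester face. Opening at the primary carbon with BnONa in BnOH–THF (50 °C; ester exchange is degenerate) gives the benzyl ether benzyl (1S,2S,3R)-2,7-bis(benzyloxy)-3-[(benzyloxy)methyl]-3-hydroxy-6-methoxy-1-[3,4,5-tris(benzyloxy)phenyl]-1,2,3,4-tetrahydronaphthalene-2-carboxylate F5. F5 is debenzylated under the conditions of step 11 to give 17.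

**Further compounds**

F1 | step 6 | 4-bromo-2,6-bis(benzyloxy)phenol | Oc1c(OCc2ccccc2)cc(Br)cc1OCc1ccccc1
F2 | step 6 | 2,6-bis(benzyloxy)-4-[[5-(benzyloxy)-2-bromo-4-methoxyphenyl](hydroxy)methyl]phenol (racemic) | COc1cc(Br)c(cc1OCc1ccccc1)C(O)c1cc(OCc2ccccc2)c(O)c(OCc2ccccc2)c1
F3 | step 8 | benzyl (2S)-2-(benzyloxy)-2-[(S)-[5-(benzyloxy)-2-bromo-4-methoxyphenyl][3,4,5-tris(benzyloxy)phenyl]methyl]-3-[(trimethylsilyl)oxy]but-3-enoate | COc1cc(Br)c(cc1OCc1ccccc1)[C@H](c1cc(OCc2ccccc2)c(OCc2ccccc2)c(OCc2ccccc2)c1)[C@@](OCc1ccccc1)(C(=O)OCc1ccccc1)C(=C)O[Si](C)(C)C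
F4 | step 10 | benzyl (1S,2S,3R)-2,7-bis(benzyloxy)-6-methoxy-1-[3,4,5-tris(benzyloxy)phenyl]-1,4-dihydro-2H-spiro[naphthalene-3,2'-oxirane]-2-carboxylate | COc1cc2c(cc1OCc1ccccc1)[C@H](c1cc(OCc3ccccc3)c(OCc3ccccc3)c(OCc3ccccc3)c1)[C@@](OCc1ccccc1)(C(=O)OCc1ccccc1)[C@]1(CO1)C2
F5 | step 10 | benzyl (1S,2S,3R)-2,7-bis(benzyloxy)-3-[(benzyloxy)methyl]-3-hydroxy-6-methoxy-1-[3,4,5-tris(benzyloxy)phenyl]-1,2,3,4-tetrahydronaphthalene-2-carboxylate | COc1cc2c(cc1OCc1ccccc1)[C@H](c1cc(OCc3ccccc3)c(OCc3ccccc3)c(OCc3ccccc3)c1)[C@@](OCc1ccccc1)(C(=O)OCc1ccccc1)[C@](O)(COCc1ccccc1)C2
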